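**Strategy**

Everything rests on opening ring A at C10–C23. C23, the spiro atom of rings A and D, is a fully substituted carbinol carbon attached directly to the alkene carbon C10, the pattern left by an alkenylmetal adding to a ketone. A single Ni/Cr-mediated closure makes this bond, ring A and the C23 stereocentre. Its precursor is the cis-fused B/C lactone–cyclopentane bearing, both on the concave face, a (Z)-iodoalkenyl arm at C12 (C4 already set) and an α-silyloxy ketone arm at C21 next to the free C18 hydroxyl. C25 travels as a silyl ether and becomes the lactone carbonyl only after the closure.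

Key step: step 21

**Remarks**

- **Atom labels:** C1 to O29 are the heavy atoms of the target SMILES in the order written. "Convex" is the face of the cis-fused B/C bicycle that carries H16 and H22, and "concave" is the opposite face.
- **Structure check:** The iodoalkene must have C4 trans to C12 (iodine cis to C12, Z). C28 is S and maps onto (S)-α-hydroxy-γ-butyrolactone. O24 cis to C18 corresponds to C23 S. With these assignments the precursor and the product of step 21 agree with the target at C4, C12, C16, C18, C21, C22 and C28, so no descriptor needs correction.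
- **C25 in the precursor:**
  - C25 is carried as a tert-butyldiphenylsilyl ether and not as an ester.
  - A 3-silyloxy-4-oxo ester would lose silanol by β-elimination under the enolate chemistry of steps 16 and 18.
  - After ring closure a C25 ester would also have to compete with the C6 ester for O24.
  - Ring D is closed by oxidation instead, still two steps after the key step.
- **Placement of the arms:** Both arms sit on the concave face, which is the less stable placement at C12 and at C21. Each is therefore set by delivering hydrogen last from the convex face (steps 11 and 18), and no basic step follows step 18.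
- **Assumption:** The two C23 carbinol epimers formed in step 9 are carried on together (no descriptor at C23 in their SMILES), because step 20 removes this centre.
- **Origin of the stereocentres:**

| Element | Source |
|---|---|
| C16 | commercial enone |
| C28 | commercial hydroxy lactone |
| C22 | step 3 |
| C21 | step 11 |
| C18 | step 13 |
| C11 (temporary) | step 16 |
| C4 and the alkene geometry | step 17 |
| C12 | step 18 |
| C23 | step 21 |

**Route**

Step 1
Reactants: 1 (R)-4-(tert-butyldimethylsilyloxy)cyclopent-2-en-1-one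
Product: 2 (R)-4-(tert-butyldimethylsilyloxy)-2-iodocyclopent-2-en-1-one
Conditions: I2, pyridine–CH2Cl2 (1:1), 0 °C → rt
Reagents that add atoms: iodine, II
Why: α-Iodination of an enone (conjugate addition of pyridine, iodination of the enolate, elimination) places the halogen on C21 only and leaves the C16 stereocentre of the commercial enone untouched.

Step 2
Reactants: 2 (R)-4-(tert-butyldimethylsilyloxy)-2-iodocyclopent-2-en-1-one
Product: 3 (1S,4R)-4-(tert-butyldimethylsilyloxy)-2-iodocyclopent-2-en-1-ol
Conditions: NaBH4, CeCl3·7H2O, MeOH, −78 → −20 °C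
Reagents that add atoms: none
Why: Luche reduction gives clean 1,2-reduction, and hydride approaches anti to the C16 silyloxy group, so the new C18 hydroxyl is cis to O15.

Step 3
Reactants: 3 (1S,4R)-4-(tert-butyldimethylsilyloxy)-2-iodocyclopent-2-en-1-ol; 4 trimethyl orthoacetate
Product: 6 methyl 2-[(1R,5R)-5-(tert-butyldimethylsilyloxy)-2-iodocyclopent-2-en-1-yl]acetate, via mixed ketene acetal 5 (not isolated)
Conditions: 4 (10 equiv), EtCO2H (cat.), xylenes, 140 °C, MeOH distilled off
Reagents that add atoms: none
Why: The Johnson–Claisen rearrangement is suprafacial, so the C12–C13 acetate unit is delivered to C22 on the face that carried the C18 oxygen (cis to O15, which sets C22), while the double bond moves to C18=C21 and keeps the iodine for step 9.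

Step 4
Reactants: 6 methyl 2-[(1R,5R)-5-(tert-butyldimethylsilyloxy)-2-iodocyclopent-2-en-1-yl]acetate
Product: 8 (3aR,6aR)-4-iodo-3,3a,6,6a-tetrahydro-2H-cyclopenta[b]furan-2-one (rings B and C with iodine on C21), via hydroxy ester 7 (not isolated)
Conditions: 2 M aq. HCl, THF, rt
Reagents that add atoms: none
Why: Acid cleaves the only silyl ether, and the freed C16 hydroxyl, held cis to the acetate chain, closes ring B by lactonisation (intramolecular transesterification).

Step 5
Reactants: 9 (S)-3-hydroxydihydrofuran-2(3H)-one
Product: 10 (S)-3-(tert-butyldimethylsilyloxy)dihydrofuran-2(3H)-one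
Conditions: t-BuMe2SiCl, imidazole, DMF, rt
Reagents that add atoms: tert-butyldimethylsilyl chloride, CC(C)(C)[Si](C)(C)Cl
Why: Imidazole-promoted silylation protects O29 with a group that lasts to the end and does not touch C28, which comes from the chiral pool with the S configuration of the target.

Step 6
Reactants: 10 (S)-3-(tert-butyldimethylsilyloxy)dihydrofuran-2(3H)-one
Product: 11 (S)-2-(tert-butyldimethylsilyloxy)-4-hydroxy-N-methoxy-N-methylbutanamide
Conditions: MeNH(OMe)·HCl, iPrMgCl, THF, −20 → 0 °C
Reagents that add atoms: N,O-dimethylhydroxylamine hydrochloride, CNOC.Cl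
Why: Weinreb amide formation by aminolysis of the lactone with the magnesium amide opens the ring at the acyl carbon C23 at low temperature, so C28 is not epimerised and the C25 hydroxyl is released for separate protection.

Step 7
Reactants: 11 (S)-2-(tert-butyldimethylsilyloxy)-4-hydroxy-N-methoxy-N-methylbutanamide
Product: 12 (S)-2-(tert-butyldimethylsilyloxy)-4-(tert-butyldiphenylsilyloxy)-N-methoxy-N-methylbutanamide
Conditions: t-BuPh2SiCl, imidazole, CH2Cl2, rt
Reagents that add atoms: tert-butyldiphenylsilyl chloride, CC(C)(C)[Si](Cl)(c1ccccc1)c1ccccc1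
Why: Silylation of the primary alcohol blocks relactonisation and installs an ether that is stable to base, to weak acid and to the later cleavage of the triethylsilyl group.

Step 8
Reactants: 12 (S)-2-(tert-butyldimethylsilyloxy)-4-(tert-butyldiphenylsilyloxy)-N-methoxy-N-methylbutanamide
Product: 13 (S)-2-(tert-butyldimethylsilyloxy)-4-(tert-butyldiphenylsilyloxy)butanal
Conditions: iBu2AlH, THF, −78 °C; aq. Rochelle salt
Reagents that add atoms: none
Why: Reduction of a Weinreb amide stops at the chelated aluminium hemiaminal, which releases the aldehyde only on work-up, so neither over-reduction nor epimerisation at C28 is expected.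

Step 9
Reactants: 8 iodolactone (rings B and C); 13 (S)-2-(tert-butyldimethylsilyloxy)-4-(tert-butyldiphenylsilyloxy)butanal
Product: 15 allylic alcohol (lactone 8 with iodine replaced by the C23 carbinol chain C23–C28–C27–C25; C28 S; both C23 epimers), via alkenylchromium dichloride 14 (not isolated)
Conditions: CrCl2 (4 equiv), NiCl2 (2 mol %), DMF, rt
Reagents that add atoms: none
Why: The intermolecular Nozaki–Hiyama–Kishi coupling forms C21–C23 under non-basic conditions that spare the lactone and the α-silyloxy aldehyde stereocentre, and the new C23 carbinol centre (Felkin–Anh epimer expected to prevail) needs no control because step 20 turns it into a ketone.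

Step 10
Reactants: 15 allylic alcohol
Product: 16 C23 triethylsilyl ether of 15
Conditions: Et3SiOTf, 2,6-lutidine, CH2Cl2, −78 °C
Reagents that add atoms: triethylsilyl triflate, CC[Si](CC)(CC)OS(=O)(=O)C(F)(F)F
Why: Silylation with the reactive triflate covers the hindered allylic C23 hydroxyl with the most labile of the three silyl groups, so that it alone can be removed in step 19.

Step 11
Reactants: 16 C23 triethylsilyl ether
Product: 18 saturated bicyclic lactone with the C18 hydroxyl on the convex face and the C21 chain on the concave face, via C18 alkylborane 17 (not isolated)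
Conditions: BH3·THF, THF, 0 °C → rt; then 30% H2O2, aq. NaHCO3, 0 °C → rt
Reagents that add atoms: hydrogen peroxide, OO
Why: Hydroboration–oxidation is a syn anti-Markovnikov addition: boron goes to the less substituted C18 and hydrogen to C21 from the convex face of the cis-fused bicycle, which sets C21 by turning the C23 chain to the concave face, and BH3 reacts with the alkene faster than with the lactone.

Step 12
Reactants: 18 C18 secondary alcohol
Product: 19 C18 ketone (C21 chain still on the concave face)
Conditions: Dess–Martin periodinane, NaHCO3, CH2Cl2, 0 °C → rt; used without chromatography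
Reagents that add atoms: none
Why: Dess–Martin oxidation under buffered neutral conditions converts the only free alcohol into the C18 ketone without epimerising the adjacent C21 centre or eliminating O15, and the ketone is used at once.

Step 13
Reactants: 19 C18 ketone
Product: 20 C18 tertiary alcohol (methyl C19 convex; O20 concave and cis to the C21 chain)
Conditions: CeCl3 (anhydrous, 1.6 equiv), MeMgBr (1.5 equiv), THF, −78 °C
Reagents that add atoms: methylmagnesium bromide, C[Mg]Br
Why: Organocerium 1,2-addition is strongly nucleophilic but barely basic, so the ketone is methylated faster than it enolises and faster than the lactone reacts, and attack from the convex face anti to the C21 chain sets C18 with the methyl group convex and O20 concave.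

Step 14
Reactants: 21 methacrolein; 22 (triphenylphosphoranylidene)acetaldehyde
Product: 23 (E)-4-methylpenta-2,4-dienal
Conditions: toluene, 70 °C, sealed tube
Reagents that add atoms: none
Why: Wittig olefination with a stabilised formyl ylide extends methacrolein by C10–C11 and gives the E-dienal.

Step 15
Reactants: 23 (E)-4-methylpenta-2,4-dienal
Product: 24 (Z)-2-iodo-4-methylpenta-2,4-dienal
Conditions: I2, K2CO3, DMAP (cat.), THF–H2O (1:1), rt
Reagents that add atoms: iodine, II
Why: Amine-catalysed α-iodination of an enal (addition, iodination, elimination) gives the more stable Z-iodoenal, in which the formyl group stays trans to the isopropenyl group.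

Step 16
Reactants: 20 C18 tertiary alcohol; 24 (Z)-2-iodo-4-methylpenta-2,4-dienal
Product: 26 anti-aldol adduct (C11 carbinol R; dienyl iodide arm on the convex face at C12), via dilithium enolate alkoxide 25 (not isolated)
Conditions: LiN(iPr)2 (2.1 equiv), THF, −78 °C; 24; AcOH, −78 °C
Reagents that add atoms: none
Why: Aldol addition of a lactone lithium enolate: the ring locks the E(O) enolate geometry, so a Zimmerman–Traxler chair gives the anti adduct, attack on the convex face then makes C11 R as needed for step 17, and the convex placement of the arm at C12 is corrected in step 18.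

Step 17
Reactants: 26 anti-aldol adduct; 4 trimethyl orthoacetate
Product: 28 β,γ-unsaturated lactone with the complete (Z)-iodoalkenyl arm (C4 S; C6 methyl ester) on the convex face at C12, via mixed ketene acetal 27 (not isolated)
Conditions: 4 (15 equiv), EtCO2H (cat.), toluene, 110 °C, MeOH removed over 4 Å molecular sieves
Reagents that add atoms: none
Why: Johnson–Claisen rearrangement through a chair with the lactone residue equatorial forms C4–C5 and brings in the C6 methyl ester, transfers the C11 configuration suprafacially to C4 (S), and gives the alkene with C12 trans to C4, that is with iodine cis to C12 (Z).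

Step 18
Reactants: 28 lactone with the arm on the convex face
Product: 30 C12 epimer of 28 with the (Z)-iodoalkenyl arm on the concave face, via dipotassium dienolate 29 (not isolated)
Conditions: KN(SiMe3)2 (2.1 equiv), THF, −78 °C; then transferred by cannula into AcOH–THF, −78 °C
Reagents that add atoms: none
Why: Kinetic protonation of a lactone dienolate: removal of the doubly activated C12 hydrogen flattens C12, and the proton returns to the α-carbon from the open convex face because ring C and the C21 chain close the concave face, which turns the alkenyl arm to the concave face and leaves C4 and the Z-alkene unchanged.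

Step 19
Reactants: 30 lactone with both arms on the concave face
Product: 31 C18,C23-diol
Conditions: HF·pyridine, pyridine, THF, 0 °C
Reagents that add atoms: none
Why: Graded silyl ether cleavage: buffered HF·pyridine removes the triethylsilyl ether much faster than the secondary tert-butyldimethylsilyl and the primary tert-butyldiphenylsilyl ether, and the weakly acidic medium does not epimerise C12.

Step 20
Reactants: 31 C18,C23-diol
Product: 32 keto iodide (rings B and C; Z-iodoalkenyl arm at C12; C23 ketone arm at C21 with C28 silyl ether; free C18 hydroxyl)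
Conditions: Dess–Martin periodinane, NaHCO3, CH2Cl2, 0 °C → rt
Reagents that add atoms: none
Why: Dess–Martin oxidation touches only the secondary C23 alcohol (the C18 hydroxyl is tertiary) and its neutral buffered medium avoids retro-aldol cleavage and epimerisation at C12 or C21 in the β-hydroxy ketone.

Step 21
Reactants: 32 keto iodide
Product: 34 tricyclic C23 tertiary alcohol (rings A and B and C; ring D still open; C23 S), via alkenylchromium dichloride 33 (not isolated)
Conditions: CrCl2 (10 equiv), NiCl2 (0.1 equiv), degassed DMSO (0.005 M), rt → 45 °C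
Reagents that add atoms: none
Why: CrCl2 first reduces the nickel salt to zerovalent nickel; oxidative addition of this species to the C10–I bond (alkene geometry retained) and hand-over of the alkenyl group to trivalent chromium produce 33, whose carbon–chromium bond adds across the C23 carbonyl, so the step is an intramolecular Nozaki–Hiyama–Kishi reaction of an alkenyl iodide with a ketone, a known but less common relative of the aldehyde coupling. Ring A closes in the 6-exo-trig mode, the carbonyl oxygen staying outside the new ring. The usual weakness of ketone acceptors, their low reactivity, is offset by the α-oxygen at C28, which raises the electrophilicity of C23, and by the concave placement of both arms, which holds C10 within bonding reach of C23. The new C23 centre is under substrate control: trivalent chromium bridges the ketone oxygen and the free C18 hydroxyl on the concave face while the bulky C28 chain turns to the convex face, so C10 attacks the face that leaves O24 cis to C18. The step needs selectivity for the ketone over the C6 ester and the lactone and must not deprotonate C12–H or C21–H, which the low basicity and the carbonyl selectivity of alkenylchromium reagents secure. The Z geometry (iodine cis to C12) is what makes the closure geometrically possible, and high dilution with little nickel suppresses dimerisation of the alkenyl iodide.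

Step 22
Reactants: 34 tricyclic C23 tertiary alcohol
Product: 35 tetraol (free hydroxyls at C18 and C23 and C25 and C28)
Conditions: HF·pyridine (excess), THF, 0 °C → rt
Reagents that add atoms: none
Why: Fluoride-driven desilylation under mildly acidic conditions frees O29 and the C25 hydroxyl without base, so the β,γ-unsaturated lactone, the C6 ester and the tertiary alcohols are left alone.

Step 23
Reactants: 35 tetraol
Product: 38 CNP0148106.2 (target), via hydroxy aldehyde 36 (not isolated), via lactol 37 (not isolated)
Conditions: TEMPO (0.2 equiv), PhI(OAc)2 (2.5 equiv), CH2Cl2, rt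
Reagents that add atoms: none
Why: TEMPO/PhI(OAc)2 oxidative lactonisation of a 1,4-diol: the oxoammonium salt oxidises only the unhindered primary C25 alcohol, the C23 hydroxyl traps the aldehyde as a five-membered lactol, and a second oxidation gives spirolactone D while the hindered secondary C28 hydroxyl and the alkenes survive.

**Compound list**

1 | (R)-4-(tert-butyldimethylsilyloxy)cyclopent-2-en-1-one | O=C1C=C[C@H](O[Si](C)(C)C(C)(C)C)C1 | starting material
2 | (R)-4-(tert-butyldimethylsilyloxy)-2-iodocyclopent-2-en-1-one | O=C1C(I)=C[C@H](O[Si](C)(C)C(C)(C)C)C1 | intermediate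
3 | (1S,4R)-4-(tert-butyldimethylsilyloxy)-2-iodocyclopent-2-en-1-ol (cis) | O[C@@H]1C(I)=C[C@H](O[Si](C)(C)C(C)(C)C)C1 | intermediate
4 | trimethyl orthoacetate | CC(OC)(OC)OC | starting material
5 | 1-methoxyvinyl ether of 3 (mixed ketene acetal) | C=C(OC)O[C@@H]1C(I)=C[C@H](O[Si](C)(C)C(C)(C)C)C1 | intermediate
6 | methyl 2-[(1R,5R)-5-(tert-butyldimethylsilyloxy)-2-iodocyclopent-2-en-1-yl]acetate | COC(=O)C[C@H]1C(I)=CC[C@H]1O[Si](C)(C)C(C)(C)C | intermediate
7 | methyl 2-[(1R,5R)-5-hydroxy-2-iodocyclopent-2-en-1-yl]acetate | COC(=O)C[C@H]1C(I)=CC[C@H]1O | intermediate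
8 | (3aR,6aR)-4-iodo-3,3a,6,6a-tetrahydro-2H-cyclopenta[b]furan-2-one | O=C1C[C@H]2C(I)=CC[C@H]2O1 | intermediate
9 | (S)-3-hydroxydihydrofuran-2(3H)-one | O=C1OCC[C@@H]1O | starting material
10 | (S)-3-(tert-butyldimethylsilyloxy)dihydrofuran-2(3H)-one | O=C1OCC[C@@H]1O[Si](C)(C)C(C)(C)C | intermediate
11 | (S)-2-(tert-butyldimethylsilyloxy)-4-hydroxy-N-methoxy-N-methylbutanamide | CON(C)C(=O)[C@@H](O[Si](C)(C)C(C)(C)C)CCO | intermediate
12 | (S)-2-(tert-butyldimethylsilyloxy)-4-(tert-butyldiphenylsilyloxy)-N-methoxy-N-methylbutanamide | CON(C)C(=O)[C@@H](O[Si](C)(C)C(C)(C)C)CCO[Si](c1ccccc1)(c1ccccc1)C(C)(C)C | intermediate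
13 | (S)-2-(tert-butyldimethylsilyloxy)-4-(tert-butyldiphenylsilyloxy)butanal | O=C[C@@H](O[Si](C)(C)C(C)(C)C)CCO[Si](c1ccccc1)(c1ccccc1)C(C)(C)C | intermediate
14 | alkenylchromium dichloride from 8 (chromium on C21) | O=C1C[C@H]2C([Cr](Cl)Cl)=CC[C@H]2O1 | intermediate
15 | allylic alcohol: lactone with C18=C21 alkene and C23 carbinol chain on C21 (C28 S, C23 epimers) | O=C1C[C@H]2C(=CC[C@H]2O1)C(O)[C@@H](O[Si](C)(C)C(C)(C)C)CCO[Si](c1ccccc1)(c1ccccc1)C(C)(C)C | intermediate
16 | C23 triethylsilyl ether of 15 | O=C1C[C@H]2C(=CC[C@H]2O1)C(O[Si](CC)(CC)CC)[C@@H](O[Si](C)(C)C(C)(C)C)CCO[Si](c1ccccc1)(c1ccccc1)C(C)(C)C | intermediate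
17 | C18 alkylborane (boron and H21 on the convex face) | O=C1C[C@@H]2[C@H](O1)C[C@@H](B)[C@@H]2C(O[Si](CC)(CC)CC)[C@@H](O[Si](C)(C)C(C)(C)C)CCO[Si](c1ccccc1)(c1ccccc1)C(C)(C)C | intermediate
18 | C18 secondary alcohol (hydroxyl convex, C21 chain concave) | O=C1C[C@@H]2[C@H](O1)C[C@@H](O)[C@@H]2C(O[Si](CC)(CC)CC)[C@@H](O[Si](C)(C)C(C)(C)C)CCO[Si](c1ccccc1)(c1ccccc1)C(C)(C)C | intermediate
19 | C18 ketone | O=C1C[C@@H]2[C@H](O1)CC(=O)[C@@H]2C(O[Si](CC)(CC)CC)[C@@H](O[Si](C)(C)C(C)(C)C)CCO[Si](c1ccccc1)(c1ccccc1)C(C)(C)C | intermediate
20 | C18 tertiary alcohol (C18 S: methyl convex, hydroxyl concave) | O=C1C[C@@H]2[C@H](O1)C[C@](C)(O)[C@@H]2C(O[Si](CC)(CC)CC)[C@@H](O[Si](C)(C)C(C)(C)C)CCO[Si](c1ccccc1)(c1ccccc1)C(C)(C)C | intermediate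
21 | methacrolein | C=C(C)C=O | starting material
22 | (triphenylphosphoranylidene)acetaldehyde | O=CC=P(c1ccccc1)(c1ccccc1)c1ccccc1 | starting material
23 | (E)-4-methylpenta-2,4-dienal | C=C(C)/C=C/C=O | intermediate
24 | (Z)-2-iodo-4-methylpenta-2,4-dienal | C=C(C)/C=C(I)/C=O | intermediate
25 | dilithium salt of 20 (lactone enolate C12=C13, C18 alkoxide) | [Li]OC1=C[C@@H]2[C@H](O1)C[C@](C)(O[Li])[C@@H]2C(O[Si](CC)(CC)CC)[C@@H](O[Si](C)(C)C(C)(C)C)CCO[Si](c1ccccc1)(c1ccccc1)C(C)(C)C | intermediate
26 | anti-aldol adduct (C11 R, arm convex at C12, Z-iodoalkene C10=C4) | C=C(C)/C=C(I)/[C@H](O)[C@H]1C(=O)O[C@@H]2C[C@](C)(O)[C@@H]([C@H]12)C(O[Si](CC)(CC)CC)[C@@H](O[Si](C)(C)C(C)(C)C)CCO[Si](c3ccccc3)(c3ccccc3)C(C)(C)C | intermediate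
27 | 1-methoxyvinyl ether of 26 at the C11 oxygen (mixed ketene acetal) | C=C(C)/C=C(I)/[C@H](OC(=C)OC)[C@H]1C(=O)O[C@@H]2C[C@](C)(O)[C@@H]([C@H]12)C(O[Si](CC)(CC)CC)[C@@H](O[Si](C)(C)C(C)(C)C)CCO[Si](c3ccccc3)(c3ccccc3)C(C)(C)C | intermediate
28 | lactone with complete arm (C4 S, Z-iodoalkene C10=C11) on the convex face at C12 | C=C(C)[C@H](CC(=O)OC)/C(I)=C/[C@H]1C(=O)O[C@@H]2C[C@](C)(O)[C@@H]([C@H]12)C(O[Si](CC)(CC)CC)[C@@H](O[Si](C)(C)C(C)(C)C)CCO[Si](c3ccccc3)(c3ccccc3)C(C)(C)C | intermediate
29 | dipotassium salt of 28 (dienolate C13=C12–C11=C10, C18 alkoxide) | C=C(C)[C@H](CC(=O)OC)/C(I)=C/C1=C(O[K])O[C@@H]2C[C@](C)(O[K])[C@@H]([C@H]12)C(O[Si](CC)(CC)CC)[C@@H](O[Si](C)(C)C(C)(C)C)CCO[Si](c3ccccc3)(c3ccccc3)C(C)(C)C | intermediate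
30 | C12 epimer of 28 (arm on the concave face, C12 as in the target) | C=C(C)[C@H](CC(=O)OC)/C(I)=C/[C@@H]1C(=O)O[C@@H]2C[C@](C)(O)[C@@H]([C@H]12)C(O[Si](CC)(CC)CC)[C@@H](O[Si](C)(C)C(C)(C)C)CCO[Si](c3ccccc3)(c3ccccc3)C(C)(C)C | intermediate
31 | C18,C23-diol | C=C(C)[C@H](CC(=O)OC)/C(I)=C/[C@@H]1C(=O)O[C@@H]2C[C@](C)(O)[C@@H]([C@H]12)C(O)[C@@H](O[Si](C)(C)C(C)(C)C)CCO[Si](c3ccccc3)(c3ccccc3)C(C)(C)C | intermediate
32 | keto iodide, precursor of the key step | C=C(C)[C@H](CC(=O)OC)/C(I)=C/[C@@H]1C(=O)O[C@@H]2C[C@](C)(O)[C@@H]([C@H]12)C(=O)[C@@H](O[Si](C)(C)C(C)(C)C)CCO[Si](c3ccccc3)(c3ccccc3)C(C)(C)C | intermediate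
33 | alkenylchromium dichloride from 32 (chromium on C10) | C=C(C)[C@H](CC(=O)OC)/C([Cr](Cl)Cl)=C/[C@@H]1C(=O)O[C@@H]2C[C@](C)(O)[C@@H]([C@H]12)C(=O)[C@@H](O[Si](C)(C)C(C)(C)C)CCO[Si](c3ccccc3)(c3ccccc3)C(C)(C)C | intermediate
34 | tricyclic C23 tertiary alcohol, product of the key step (C23 S, O24 cis to C18) | C=C(C)[C@H](CC(=O)OC)C1=C[C@@H]2C(=O)O[C@@H]3C[C@](C)(O)[C@@H]([C@H]23)[C@@]1(O)[C@@H](O[Si](C)(C)C(C)(C)C)CCO[Si](c4ccccc4)(c4ccccc4)C(C)(C)C | intermediate
35 | tetraol | C=C(C)[C@H](CC(=O)OC)C1=C[C@@H]2C(=O)O[C@@H]3C[C@](C)(O)[C@@H]([C@H]23)[C@@]1(O)[C@@H](O)CCO | intermediate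
36 | C25 hydroxy aldehyde | C=C(C)[C@H](CC(=O)OC)C1=C[C@@H]2C(=O)O[C@@H]3C[C@](C)(O)[C@@H]([C@H]23)[C@@]1(O)[C@@H](O)CC=O | intermediate
37 | spiro lactol (C25 anomers) | C=C(C)[C@H](CC(=O)OC)C1=C[C@@H]2C(=O)O[C@@H]3C[C@](C)(O)[C@@H]([C@H]23)[C@]12OC(O)C[C@@H]2O | intermediate
38 | CNP0148106.2 (C4 S, C12 S, C16 R, C18 S, C21 R, C22 R, C23 S, C28 S) | C=C(C)[C@H](CC(=O)OC)C1=C[C@@H]2C(=O)O[C@@H]3C[C@](C)(O)[C@@H]([C@H]23)[C@]12OC(=O)C[C@@H]2O | target

**Step count**

- Total step count: 23.
- Longest linear sequence: 17 steps (steps 1–4, 9–13 and 16–23).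

**Steps most likely to fail**

**Step 21.**
- What may go wrong: the hindered alkenylchromium species may add to the ketone too slowly. It is then protonated, so iodine is lost without ring closure, or nickel-promoted dimerisation takes over.
- Fallback: an anionic cyclisation triggered by halogen–lithium exchange, which sets out from 32.
- N-(Trimethylsilyl)imidazole in CH2Cl2 caps the C18 hydroxyl and gives the C18 trimethylsilyl ether of the keto iodide F1.
- t-BuLi (2 equiv) in THF–Et2O–pentane at −100 °C exchanges iodine for lithium faster than it attacks a carbonyl group or removes a proton.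
- The alkenyllithium F2, with its geometry retained, closes at once on the neighbouring C23 ketone. The C28 chain again avoids the concave face. The product is the C18 trimethylsilyl ether of the tricyclic alcohol F3.
- The HF·pyridine treatment of step 22 removes all three silyl groups, and the route is rejoined at 35.

**Step 18.**
- What may go wrong:
  - The bulky amide base may remove the concave-face hydrogen at C12 only slowly.
  - Protonation may be poorly face-selective or may occur at the γ-carbon.
  - The strained product may drift back to the convex-arm epimer during work-up.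
- Fallback: enolisation and protonation are separated, setting out from 28.
- Soft enolisation with Me3SiOTf and Et3N in CH2Cl2 at 0 °C, in which activation of the carbonyl oxygen makes the C12 hydrogen far more acidic, gives the isolable silyl ketene acetal with a silylated C18 hydroxyl F4.
- Protonation at −78 °C in toluene follows, with the SnCl4·BINOL complex, a Brønsted acid assisted by a Lewis acid. The BINOL enantiomer is chosen to reinforce the convex-face bias. This delivers the C18 trimethylsilyl ether of the concave-arm lactone F5.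
- The HF·pyridine treatment of step 19 removes the trimethylsilyl and the triethylsilyl group together, and the route is rejoined at 31.

**Step 17.**
- What may go wrong: acid and heat may ionise or dehydrate the doubly activated C11 carbinol, or may induce retro-aldol cleavage, before the ketene acetal has formed.
- Fallback: the ketene acetal is built by selenoxide elimination under non-acidic conditions, setting out from 26.
- Alkoxyselenation of methyl vinyl ether with PhSeBr and iPr2NEt in CH2Cl2 at −78 °C attaches the C11 oxygen and gives the mixed methyl 2-(phenylselanyl)ethyl acetal F6.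
- NaIO4 with NaHCO3 in aqueous MeOH gives the selenoxide F7.
- Warming in toluene with iPr2NH brings about syn elimination to ketene acetal 27. This rearranges as in the main route, and the route is rejoined at 28.

**Further compounds**

F1 | step 21 | C18 trimethylsilyl ether of keto iodide 32 | C=C(C)[C@H](CC(=O)OC)/C(I)=C/[C@@H]1C(=O)O[C@@H]2C[C@](C)(O[Si](C)(C)C)[C@@H]([C@H]12)C(=O)[C@@H](O[Si](C)(C)C(C)(C)C)CCO[Si](c3ccccc3)(c3ccccc3)C(C)(C)C
F2 | step 21 | alkenyllithium from F1 (lithium on C10) | C=C(C)[C@H](CC(=O)OC)/C([Li])=C/[C@@H]1C(=O)O[C@@H]2C[C@](C)(O[Si](C)(C)C)[C@@H]([C@H]12)C(=O)[C@@H](O[Si](C)(C)C(C)(C)C)CCO[Si](c3ccccc3)(c3ccccc3)C(C)(C)C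
F3 | step 21 | C18 trimethylsilyl ether of tricyclic alcohol 34 | C=C(C)[C@H](CC(=O)OC)C1=C[C@@H]2C(=O)O[C@@H]3C[C@](C)(O[Si](C)(C)C)[C@@H]([C@H]23)[C@@]1(O)[C@@H](O[Si](C)(C)C(C)(C)C)CCO[Si](c4ccccc4)(c4ccccc4)C(C)(C)C
F4 | step 18 | trimethylsilyl ketene acetal of 28 with C18 trimethylsilyl ether | C=C(C)[C@H](CC(=O)OC)/C(I)=C/C1=C(O[Si](C)(C)C)O[C@@H]2C[C@](C)(O[Si](C)(C)C)[C@@H]([C@H]12)C(O[Si](CC)(CC)CC)[C@@H](O[Si](C)(C)C(C)(C)C)CCO[Si](c3ccccc3)(c3ccccc3)C(C)(C)C
F5 | step 18 | C18 trimethylsilyl ether of 30 | C=C(C)[C@H](CC(=O)OC)/C(I)=C/[C@@H]1C(=O)O[C@@H]2C[C@](C)(O[Si](C)(C)C)[C@@H]([C@H]12)C(O[Si](CC)(CC)CC)[C@@H](O[Si](C)(C)C(C)(C)C)CCO[Si](c3ccccc3)(c3ccccc3)C(C)(C)C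
F6 | step 17 | mixed methyl 2-(phenylselanyl)ethyl acetal of 26 at the C11 oxygen (acetal epimers) | C=C(C)/C=C(I)/[C@H](OC(C[Se]c4ccccc4)OC)[C@H]1C(=O)O[C@@H]2C[C@](C)(O)[C@@H]([C@H]12)C(O[Si](CC)(CC)CC)[C@@H](O[Si](C)(C)C(C)(C)C)CCO[Si](c3ccccc3)(c3ccccc3)C(C)(C)C
F7 | step 17 | selenoxide of F6 | C=C(C)/C=C(I)/[C@H](OC(C[Se](=O)c4ccccc4)OC)[C@H]1C(=O)O[C@@H]2C[C@](C)(O)[C@@H]([C@H]12)C(O[Si](CC)(CC)CC)[C@@H](O[Si](C)(C)C(C)(C)C)CCO[Si](c3ccccc3)(c3ccccc3)C(C)(C)C
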